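**Retrosynthetic overview**
1. All twenty skeletal carbons come from all-E-geranylgeraniol 1; no C–C bond is made outside the ring-forming step.
2. The side-chain stereocentre (C-14) is set first: Sharpless epoxide 2, then a C–O-retentive, hydroxyl-directed opening to the exo-methylene diol 3, then diacetate 4.
3. Key disconnection: C4–C5 and C9–C10 of the decalin are cut together, so the last step is an acid-controlled, proton-initiated bicyclization of acyclic 4 through cation 5, ending by loss of H-7 to give target 6 directly.
4. Ring order: ring A then ring B, both in that single final operation; nothing is done after the rings exist.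

Assumption: the (S,S)-acid of step 4 (and the (R)-binaphthol acid of its fallback) is taken to select the chain fold that gives the 5S,9S,10S ring series; if the observed sense is the reverse, the mirror-image acid is used and nothing else changes.

Labdane numbering is used for 5 and 6; C-2 of the open chain in 2–4 becomes C-14 of the target.

Step 1
Reactants: 1 all-E-geranylgeraniol [(2E,6E,10E)-3,7,11,15-tetramethylhexadeca-2,6,10,14-tetraen-1-ol; commercial, produced in bulk from annatto]
Product: 2 (2R,3R)-2,3-epoxygeranylgeraniol
Conditions: Ti(OiPr)4 (10 mol %), D-(−)-diethyl tartrate (12 mol %), t-BuOOH (2 equiv, decane), 4 Å molecular sieves, CH2Cl2, −20 °C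
Reagents that add atoms: tert-butyl hydroperoxide, CC(C)(C)OO
Why: Sharpless asymmetric epoxidation: the titanium tartrate binds the allylic alkoxide and so oxidises only the 2,3-alkene of the four, and the D-(−)-tartrate delivers oxygen to the face that gives the (2R,3R)-epoxide (typically ≥94% ee for geraniol-type E-allylic alcohols), which fixes the carbon that becomes C-14.

Step 2
Reactants: 2 (2R,3R)-2,3-epoxygeranylgeraniol
Product: 3 (2S,6E,10E)-7,11,15-trimethyl-3-methylidenehexadeca-6,10,14-triene-1,2-diol
Conditions: Ti(OiPr)4 (2.0 equiv), CH2Cl2, 23 °C, 16 h (40 °C if slow); 10% aq. tartaric acid work-up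
Reagents that add atoms: none
Why: Hydroxyl-directed titanium alkoxide epoxy alcohol rearrangement (epoxide-to-allylic alcohol isomerization by syn β-elimination): titanium held on O-1 activates the epoxide, the tertiary C3–O bond stretches and a ligand alkoxide removes a proton from the C-3 methyl, which is cis to the CH2O–Ti arm in the E-derived epoxide, so the exo-methylene diol forms, and because the C2–O bond is never broken the centre keeps its geometry (it reads S only because the CIP ranks change).

Step 3
Reactants: 3 (2S,6E,10E)-7,11,15-trimethyl-3-methylidenehexadeca-6,10,14-triene-1,2-diol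
Product: 4 (2S,6E,10E)-7,11,15-trimethyl-3-methylidenehexadeca-6,10,14-triene-1,2-diyl diacetate
Conditions: Ac2O (3 equiv), pyridine, 4-(dimethylamino)pyridine (5 mol %), CH2Cl2, 0 °C → rt
Reagents that add atoms: acetic anhydride, CC(=O)OC(C)=O
Why: Nucleophilic-catalysis acylation (DMAP-catalysed esterification) of the primary and the secondary allylic hydroxyl under basic conditions that touch neither the alkenes nor the stereocentre.

Step 4
Reactants: 4 (2S,6E,10E)-7,11,15-trimethyl-3-methylidenehexadeca-6,10,14-triene-1,2-diyl diacetate
Product: 6 (14S)-labda-7,13(16)-diene-14,15-diyl diacetate, via 8-labdanyl cation 5 (not isolated)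
Conditions: (S,S)-imidodiphosphorimidate acid HN[P(=NSO2CF3)(O2C20H10Ar2)]2, O2C20H10Ar2 = (S)-3,3′-diaryl-1,1′-binaphthalene-2,2′-diolate, Ar = 3,5-(CF3)2C6H3 (5 mol %), (CF3)3COH/CH2Cl2 (4:1), −20 °C; AgNO3–silica chromatography
Reagents that add atoms: none
Why: Proposed new method: the confined chiral Brønsted acid in a fluorinated alcohol protonates only the terminal isopropylidene alkene (the 3-methylidene alkene is switched off by its two acetoxy groups) on the face it selects, the chair–chair folded all-E triene closes ring A and ring B by two anti additions to give trans-decalin cation 5 with 5α-H, 10β-CH3 and the C-9 side chain equatorial, and loss of the axial, orbital-aligned H-7 to the catalyst anion (Zaitsev; any exocyclic isomer can re-enter 5 under the acid) gives the 7-ene with C-14 untouched; the closest known reaction type is the imidodiphosphorimidate-catalysed asymmetric head-to-tail cyclization of homofarnesol to ambrox in fluorinated alcohols, together with chiral Lewis-acid-assisted Brønsted acid cyclizations of polyprenoids (Stork–Eschenmoser polyene cyclization).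

**Compound list**
1 | all-E-geranylgeraniol, (2E,6E,10E)-3,7,11,15-tetramethylhexadeca-2,6,10,14-tetraen-1-ol | CC(C)=CCC/C(C)=C/CC/C(C)=C/CC/C(C)=C/CO | starting material
2 | (2R,3R)-2,3-epoxygeranylgeraniol, [(2R,3R)-3-methyl-3-[(3E,7E)-4,8,12-trimethyltrideca-3,7,11-trien-1-yl]oxiran-2-yl]methanol | CC(C)=CCC/C(C)=C/CC/C(C)=C/CC[C@@]1(C)O[C@@H]1CO | intermediate
3 | (2S,6E,10E)-7,11,15-trimethyl-3-methylidenehexadeca-6,10,14-triene-1,2-diol | CC(C)=CCC/C(C)=C/CC/C(C)=C/CCC(=C)[C@H](O)CO | intermediate
4 | (2S,6E,10E)-7,11,15-trimethyl-3-methylidenehexadeca-6,10,14-triene-1,2-diyl diacetate | CC(C)=CCC/C(C)=C/CC/C(C)=C/CCC(=C)[C@H](OC(C)=O)COC(C)=O | intermediate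
5 | (14S)-14,15-diacetoxylabd-13(16)-en-8-yl cation (5α-H, 9α-H, 10β-CH3; trans-decalin, tertiary cation at C-8) | C=C(CC[C@H]1[C+](C)CC[C@H]2C(C)(C)CCC[C@]12C)[C@@H](COC(C)=O)OC(C)=O | intermediate
6 | (14S)-labda-7,13(16)-diene-14,15-diyl diacetate, (2S)-3-methylidene-5-[(1S,4aS,8aS)-2,5,5,8a-tetramethyl-1,4,4a,5,6,7,8,8a-octahydronaphthalen-1-yl]pentane-1,2-diyl diacetate | C=C(CC[C@H]1C(C)=CC[C@H]2C(C)(C)CCC[C@]12C)[C@@H](COC(C)=O)OC(C)=O | target

**Step count and risks**
Total steps: 4. Longest linear sequence: 4 (fully linear from 1).

Because C-14 is already enantiopure in 4, imperfect face control in step 4 gives the (5R,9R,10R,14S) diastereomer, not the enantiomer. It can be removed by chromatography, and the major diastereomer is then of higher ee than either stereo-determining step alone.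

The three steps most likely to fail:

1. Step 4. The risks are: proton loss from 5 toward C-17 or C-9 (8(17)- and 8-ene isomers); arrest after ring A; capture of 5 by the 13(16)-alkene with acetoxonium participation (a third ring); acid-induced allylic acetate shift; and incomplete face control. Fallback, setting out from 4 and coming back at 6: the rings are closed one after the other. Stoichiometric SnCl4·(R)-2-(2-fluorobenzyloxy)-2′-hydroxy-1,1′-binaphthyl (2.2 equiv, toluene, −78 °C) protonates the terminal alkene enantioselectively and is stopped after ring A, giving (2S,6E)-7-methyl-3-methylidene-9-[(1S)-2,6,6-trimethylcyclohex-2-en-1-yl]non-6-ene-1,2-diyl diacetate F1 (with its ring double-bond isomers). SnCl4/CF3CO2H (CH2Cl2, −78 °C) then re-protonates the ring alkene and closes ring B under control of the C-5 centre, rejoining the route at 6.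

2. Step 2. The risks are competing proton removal from C-4 of the chain (giving the 3-ene-1,2-diol) and isopropoxide opening at C-3. Fallback, setting out from 2 and coming back at 3: a silylative opening–elimination replaces the directed rearrangement. Me3SiOTf (2.2 equiv) with 2,6-lutidine (toluene, −78 °C) silylates O-1 and opens the epoxide at the tertiary carbon, and 1,8-diazabicyclo[5.4.0]undec-7-ene (DBU) then removes a methyl proton, giving (2S,6E,10E)-7,11,15-trimethyl-3-methylidene-1,2-bis(trimethylsilyloxy)hexadeca-6,10,14-triene F2. K2CO3 in MeOH removes both silyl groups and returns to 3.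

3. Step 1. The tertiary epoxy alcohol is acid-labile on work-up, and its ee fixes C-14 for the whole route. Fallback, setting out from 1 and coming back at 2: the epoxide is made by iminium catalysis on the enal. MnO2 (CH2Cl2, rt) oxidises 1 to (2E,6E,10E)-3,7,11,15-tetramethylhexadeca-2,6,10,14-tetraenal F3. H2O2 with (S)-2-[bis(3,5-bis(trifluoromethyl)phenyl)(trimethylsilyloxy)methyl]pyrrolidine (10 mol %, CH2Cl2, rt) epoxidises only the conjugated alkene, giving (2S,3R)-3-methyl-3-[(3E,7E)-4,8,12-trimethyltrideca-3,7,11-trien-1-yl]oxirane-2-carbaldehyde F4. NaBH4 (MeOH, 0 °C) reduces the aldehyde and returns to 2.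

Further compounds
F1 | step 4 | (2S,6E)-7-methyl-3-methylidene-9-[(1S)-2,6,6-trimethylcyclohex-2-en-1-yl]non-6-ene-1,2-diyl diacetate | CC1=CCCC(C)(C)[C@@H]1CC/C(C)=C/CCC(=C)[C@H](OC(C)=O)COC(C)=O
F2 | step 2 | (2S,6E,10E)-7,11,15-trimethyl-3-methylidene-1,2-bis(trimethylsilyloxy)hexadeca-6,10,14-triene | CC(C)=CCC/C(C)=C/CC/C(C)=C/CCC(=C)[C@H](O[Si](C)(C)C)CO[Si](C)(C)C
F3 | step 1 | (2E,6E,10E)-3,7,11,15-tetramethylhexadeca-2,6,10,14-tetraenal | CC(C)=CCC/C(C)=C/CC/C(C)=C/CC/C(C)=C/C=O
F4 | step 1 | (2S,3R)-3-methyl-3-[(3E,7E)-4,8,12-trimethyltrideca-3,7,11-trien-1-yl]oxirane-2-carbaldehyde | CC(C)=CCC/C(C)=C/CC/C(C)=C/CC[C@@]1(C)O[C@@H]1C=O
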